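The plan rests on cutting the C1–C6 bond of the cyclohexa-1,4-diene ring (numbering: C1 bears the 2-acetoxypentadecyl chain, C3 the free hydroxyl, C5 the methoxy group, C6 the ring acetate). C6 is a carbinol flanked by the C1=C2 and C4=C5 double bonds, so it can be read as the adduct of a C1 alkenyl metal and a C6 enal. One intramolecular Nozaki–Hiyama–Kishi reaction forms this bond, closes the six-membered ring and creates the C6 stereocentre. Its precursor is an open-chain (2E,5Z) iodo dienal with O3 silylated and the side-chain acetate already in place; its cis enol ether is taken from methyl tetronate.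

Key step: step 13

Remark: position labels C1–C6, C1', C2', O3, O6 and O2' in the Why lines follow the target numbering, while locants inside compound names are IUPAC locants. In the open-chain intermediates the enol ether that keeps C3 and C6 cis is E by the sequence rules (OMe outranks C6 on C5), so the ring precursor is a (2E,5Z) dienal and not a Z,Z dienal.

Step 1
Reactants: 1 dodecylmagnesium bromide; 2 (R)-epichlorohydrin
Product: 3 (R)-1-chloropentadecan-2-ol
Conditions: CuI (10 mol %), THF, −40 to 0 °C; then 1 M HCl
Reagents that add atoms: none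
Why: Copper-catalysed Grignard opening of the epoxide (SN2 at the unsubstituted ring carbon) is far faster than attack at the C–Cl carbon, and the stereocentre of 2 is a spectator, so its configuration should pass unchanged into 3.

Step 2
Reactants: 3 (R)-1-chloropentadecan-2-ol; 4 lithium acetylide–ethylenediamine complex (LiC≡CH·H2NCH2CH2NH2)
Product: 6 (R)-heptadec-1-yn-4-ol, via (R)-2-tridecyloxirane 5 (not isolated)
Conditions: LiC≡CH·H2NCH2CH2NH2 (3.5 equiv), DMSO/THF, 0 °C to rt; H2O
Reagents that add atoms: none
Why: Under the basic conditions the alkoxide of 3 should close to epoxide 5 (intramolecular Williamson reaction) and acetylide then opens 5 at its terminal carbon (SN2 epoxide opening), so the carbinol carbon is never a reaction centre and keeps its R configuration.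

Step 3
Reactants: 6 (R)-heptadec-1-yn-4-ol
Product: 7 (R)-4-(triethylsilyloxy)heptadec-1-yne
Conditions: Et3SiCl, imidazole, CH2Cl2, 0 °C to rt
Reagents that add atoms: chlorotriethylsilane, CC[Si](CC)(CC)Cl
Why: Imidazole-promoted silyl ether formation on a secondary alcohol is routine, and the triethylsilyl group withstands the acetylide, hydride and hydroalumination steps yet can later be removed beside a tert-butyldimethylsilyl ether.

Step 4
Reactants: 8 methyl tetronate
Product: 9 (E)-4-hydroxy-N,3-dimethoxy-N-methylbut-2-enamide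
Conditions: MeNH(OMe)·HCl, AlMe3, CH2Cl2, 0 °C to rt; aq potassium sodium tartrate
Reagents that add atoms: N,O-dimethylhydroxylamine hydrochloride, CNOC.Cl
Why: Lactone aminolysis by the aluminium amide formed from AlMe3 and the amine salt (Weinreb amide synthesis) should open the vinylogous carbonate at its carbonyl carbon, the non-basic reagent sparing the acidic C5 hydrogens of the tetronate, and the ring origin of the alkene fixes carbonyl and CH2OH cis (E by the sequence rules).

Step 5
Reactants: 9 (E)-4-hydroxy-N,3-dimethoxy-N-methylbut-2-enamide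
Product: 10 (E)-N,3-dimethoxy-N-methyl-4-(triethylsilyloxy)but-2-enamide
Conditions: Et3SiCl, imidazole, DMF, 0 °C, on crude 9 at once
Reagents that add atoms: chlorotriethylsilane, CC[Si](CC)(CC)Cl
Why: Silyl ether formation at the primary allylic hydroxyl is fast at 0 °C and removes the nucleophile that could otherwise re-close the lactone.

Step 6
Reactants: 7 (R)-4-(triethylsilyloxy)heptadec-1-yne; 10 (E)-N,3-dimethoxy-N-methyl-4-(triethylsilyloxy)but-2-enamide
Product: 12 (2E,8R)-2-methoxy-1,8-bis(triethylsilyloxy)henicos-2-en-5-yn-4-one, via lithium acetylide 11 (not isolated)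
Conditions: 7, n-BuLi, THF, −78 °C; then 10, −78 to 0 °C; inverse quench into cold aq NaH2PO4/Na2HPO4 (pH 7)
Reagents that add atoms: none
Why: Weinreb ketone synthesis: the lithium acetylide adds once to the amide carbonyl and the chelated tetrahedral adduct holds until the quench, so over-addition is excluded and the push–pull enone keeps its E geometry.

Step 7
Reactants: 12 (2E,8R)-2-methoxy-1,8-bis(triethylsilyloxy)henicos-2-en-5-yn-4-one
Product: 13 (2E,4S,8R)-2-methoxy-1,8-bis(triethylsilyloxy)henicos-2-en-5-yn-4-ol
Conditions: Ru[(S,S)-TsNCH(Ph)CH(Ph)NH](η6-p-cymene) (5 mol %), i-PrOH, rt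
Reagents that add atoms: none
Why: Noyori asymmetric transfer hydrogenation of an alkynyl ketone: with the (S,S) catalyst the slim alkynyl group is expected to take its usual place next to the arene ligand and the bulkier β,β-disubstituted alkenyl group the other, so that hydride reaches the Re face and sets the (4S) carbinol (C3 of the target) under catalyst control, while the base-free amido complex spares the silyl ethers.

Step 8
Reactants: 13 (2E,4S,8R)-2-methoxy-1,8-bis(triethylsilyloxy)henicos-2-en-5-yn-4-ol
Product: 15 (2E,4S,5Z,8R)-6-iodo-2-methoxy-1,8-bis(triethylsilyloxy)henicosa-2,5-dien-4-ol, via alkenylaluminate 14 (not isolated)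
Conditions: NaAlH2(OCH2CH2OCH3)2, THF, 0 °C; EtOAc; then I2 (1.2 equiv), THF, −78 °C; aq potassium sodium tartrate/Na2S2O3
Reagents that add atoms: iodine, [I][I]
Why: Alkoxide-directed trans-hydroalumination of the propargylic alcohol puts hydride on the proximal and aluminium on the distal alkyne carbon within a five-membered aluminate, and iodinolysis of the C–Al bond with retention should give the (5Z) vinyl iodide with iodine cis to the carbinol carbon, which is not touched.

Step 9
Reactants: 15 (2E,4S,5Z,8R)-6-iodo-2-methoxy-1,8-bis(triethylsilyloxy)henicosa-2,5-dien-4-ol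
Product: 16 (2E,4S,5Z,8R)-4-(tert-butyldimethylsilyloxy)-6-iodo-2-methoxy-1,8-bis(triethylsilyloxy)henicosa-2,5-diene
Conditions: t-BuMe2SiCl, imidazole, DMAP (cat.), DMF, rt
Reagents that add atoms: tert-butyldimethylsilyl chloride, CC(C)(C)[Si](C)(C)Cl
Why: Imidazole-promoted silyl ether formation under basic conditions caps O3, which must be blocked before C6 is oxidised because a free cis hydroxy enal would close to a lactol and lose water to a furan.

Step 10
Reactants: 16 (2E,4S,5Z,8R)-4-(tert-butyldimethylsilyloxy)-6-iodo-2-methoxy-1,8-bis(triethylsilyloxy)henicosa-2,5-diene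
Product: 17 (2E,4S,5Z,8R)-4-(tert-butyldimethylsilyloxy)-6-iodo-2-methoxyhenicosa-2,5-diene-1,8-diol
Conditions: HF·pyridine, excess pyridine, THF, 0 °C to rt
Reagents that add atoms: none
Why: Fluoride-mediated silyl ether cleavage is governed by steric bulk at silicon, so both triethylsilyl ethers should be removed while the secondary tert-butyldimethylsilyl ether survives, and the excess pyridine keeps the medium from ionising the allylic C3–O bond.

Step 11
Reactants: 17 (2E,4S,5Z,8R)-4-(tert-butyldimethylsilyloxy)-6-iodo-2-methoxyhenicosa-2,5-diene-1,8-diol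
Product: 18 (2E,4S,5Z,8R)-4-(tert-butyldimethylsilyloxy)-8-hydroxy-6-iodo-2-methoxyhenicosa-2,5-dienal
Conditions: MnO2, CH2Cl2, rt, dark
Reagents that add atoms: none
Why: Chemoselective allylic oxidation: MnO2 converts only the primary allylic alcohol into the α-methoxy enal and leaves the saturated secondary alcohol, the vinyl iodide and the alkene geometries alone.

Step 12
Reactants: 18 (2E,4S,5Z,8R)-4-(tert-butyldimethylsilyloxy)-8-hydroxy-6-iodo-2-methoxyhenicosa-2,5-dienal
Product: 19 (2E,4S,5Z,8R)-8-acetoxy-4-(tert-butyldimethylsilyloxy)-6-iodo-2-methoxyhenicosa-2,5-dienal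
Conditions: Ac2O, pyridine, DMAP (cat.), CH2Cl2, 0 °C
Reagents that add atoms: acetic anhydride, CC(=O)OC(C)=O
Why: DMAP-catalysed acylation of the remaining secondary alcohol puts the side-chain acetate of the target in place before ring closure, so that the fragile ring compounds never have to meet HF.

Step 13
Reactants: 19 (2E,4S,5Z,8R)-8-acetoxy-4-(tert-butyldimethylsilyloxy)-6-iodo-2-methoxyhenicosa-2,5-dienal
Product: 21 (2R)-1-[(3R,6S)-3-(tert-butyldimethylsilyloxy)-6-hydroxy-5-methoxycyclohexa-1,4-dien-1-yl]pentadecan-2-yl acetate, via alkenylchromium 20 (not isolated)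
Conditions: CrCl2 (6 equiv), (S)-N-[2-(4-isopropyl-4,5-dihydrooxazol-2-yl)-6-methylphenyl]methanesulfonamide (6.6 equiv), Et3N (6.6 equiv), THF, rt; then NiCl2 (0.2 equiv) and 19 by syringe pump to 5 mM, rt; aq potassium sodium tartrate/NaHCO3
Reagents that add atoms: none
Why: NiCl2 is reduced by CrCl2 to zerovalent nickel, which inserts into the C1–I bond of 19 and passes the alkenyl group to trivalent chromium; alkenylchromium 20 then adds 1,2 to the C6 aldehyde, so that the C1–C6 bond, the ring and the carbinol are made together. This is the intramolecular Nozaki–Hiyama–Kishi reaction, known for 2-iodoalkenes tethered to aldehydes, and the ring closes in the 6-exo-trig mode. The (5Z) iodoalkene and the (2E) enol ether hold C1 and C6 on the same side of the chain, which should let cyclisation at 5 mM outrun dimerisation and reductive coupling of the enal. Chemoselectivity comes from the reagent, since alkenylchromium species leave esters, silyl ethers and enol ethers alone and the medium is neither acidic nor strongly basic. The new C6 centre must be S, cis to O3: a boat-like transition state with the O3 silyl ether and the chromium alkoxide both pseudo-equatorial already favours this, and the sulfonamide–oxazoline ligand on chromium is used as the antipode that sends the alkenyl group to the Si face of the aldehyde (the S ligand is tried first, its mirror image if it proves mismatched). Any trans alcohol is removed by chromatography on Et3N-washed silica.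

Step 14
Reactants: 21 (2R)-1-[(3R,6S)-3-(tert-butyldimethylsilyloxy)-6-hydroxy-5-methoxycyclohexa-1,4-dien-1-yl]pentadecan-2-yl acetate
Product: 22 (2R)-1-[(3R,6S)-6-acetoxy-3-(tert-butyldimethylsilyloxy)-5-methoxycyclohexa-1,4-dien-1-yl]pentadecan-2-yl acetate
Conditions: Ac2O, pyridine, DMAP (cat.), CH2Cl2, 0 °C
Reagents that add atoms: acetic anhydride, CC(=O)OC(C)=O
Why: DMAP-catalysed acylation of the doubly allylic C6 hydroxyl proceeds at oxygen with retention and under basic conditions that should not ionise or aromatise the skipped diene.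

Step 15
Reactants: 22 (2R)-1-[(3R,6S)-6-acetoxy-3-(tert-butyldimethylsilyloxy)-5-methoxycyclohexa-1,4-dien-1-yl]pentadecan-2-yl acetate
Product: 23 (2R)-1-[(3R,6S)-6-acetoxy-3-hydroxy-5-methoxycyclohexa-1,4-dien-1-yl]pentadecan-2-yl acetate
Conditions: Bu4NF, AcOH (1:1), THF, 0 °C to rt
Reagents that add atoms: none
Why: Fluoride-mediated cleavage of the tert-butyldimethylsilyl ether, buffered with AcOH so that neither acetate migration nor base-induced loss of AcOH with aromatisation should compete, frees O3 and gives the target with all three stereocentres unchanged.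

Compound list
1 | dodecylmagnesium bromide | CCCCCCCCCCCC[Mg]Br | starting material
2 | (R)-epichlorohydrin, (R)-2-(chloromethyl)oxirane | ClC[C@H]1CO1 | starting material
3 | (R)-1-chloropentadecan-2-ol | ClC[C@H](O)CCCCCCCCCCCCC | intermediate
4 | lithium acetylide–ethylenediamine complex, LiC≡CH·H2NCH2CH2NH2 | [Li]C#C.NCCN | starting material
5 | (R)-2-tridecyloxirane | CCCCCCCCCCCCC[C@@H]1CO1 | intermediate (not isolated)
6 | (R)-heptadec-1-yn-4-ol | CCCCCCCCCCCCC[C@H](CC#C)O | intermediate
7 | (R)-4-(triethylsilyloxy)heptadec-1-yne | CCCCCCCCCCCCC[C@H](CC#C)O[Si](CC)(CC)CC | intermediate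
8 | methyl tetronate, 4-methoxyfuran-2(5H)-one | COC1=CC(=O)OC1 | starting material
9 | (E)-4-hydroxy-N,3-dimethoxy-N-methylbut-2-enamide | CON(C)C(=O)/C=C(OC)\CO | intermediate
10 | (E)-N,3-dimethoxy-N-methyl-4-(triethylsilyloxy)but-2-enamide | CON(C)C(=O)/C=C(OC)\CO[Si](CC)(CC)CC | intermediate
11 | lithium acetylide of 7, [(R)-4-(triethylsilyloxy)heptadec-1-yn-1-yl]lithium | CCCCCCCCCCCCC[C@H](CC#C[Li])O[Si](CC)(CC)CC | intermediate (not isolated)
12 | (2E,8R)-2-methoxy-1,8-bis(triethylsilyloxy)henicos-2-en-5-yn-4-one | CCCCCCCCCCCCC[C@H](CC#CC(=O)/C=C(OC)\CO[Si](CC)(CC)CC)O[Si](CC)(CC)CC | intermediate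
13 | (2E,4S,8R)-2-methoxy-1,8-bis(triethylsilyloxy)henicos-2-en-5-yn-4-ol | CCCCCCCCCCCCC[C@H](CC#C[C@@H](O)/C=C(OC)\CO[Si](CC)(CC)CC)O[Si](CC)(CC)CC | intermediate
14 | sodium alkenylaluminate from 13: five-membered ring of Al, O4, C4, C5 and C6, two 2-methoxyethoxy groups on aluminium | CCCCCCCCCCCCC[C@H](CC1=C[C@H](/C=C(OC)\CO[Si](CC)(CC)CC)O[Al-]1(OCCOC)OCCOC)O[Si](CC)(CC)CC.[Na+] | intermediate (not isolated)
15 | (2E,4S,5Z,8R)-6-iodo-2-methoxy-1,8-bis(triethylsilyloxy)henicosa-2,5-dien-4-ol | CCCCCCCCCCCCC[C@H](C/C(I)=C/[C@@H](O)/C=C(OC)\CO[Si](CC)(CC)CC)O[Si](CC)(CC)CC | intermediate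
16 | (2E,4S,5Z,8R)-4-(tert-butyldimethylsilyloxy)-6-iodo-2-methoxy-1,8-bis(triethylsilyloxy)henicosa-2,5-diene | CCCCCCCCCCCCC[C@H](C/C(I)=C/[C@@H](O[Si](C)(C)C(C)(C)C)/C=C(OC)\CO[Si](CC)(CC)CC)O[Si](CC)(CC)CC | intermediate
17 | (2E,4S,5Z,8R)-4-(tert-butyldimethylsilyloxy)-6-iodo-2-methoxyhenicosa-2,5-diene-1,8-diol | CCCCCCCCCCCCC[C@H](C/C(I)=C/[C@@H](O[Si](C)(C)C(C)(C)C)/C=C(OC)\CO)O | intermediate
18 | (2E,4S,5Z,8R)-4-(tert-butyldimethylsilyloxy)-8-hydroxy-6-iodo-2-methoxyhenicosa-2,5-dienal | CCCCCCCCCCCCC[C@H](C/C(I)=C/[C@@H](O[Si](C)(C)C(C)(C)C)/C=C(OC)\C=O)O | intermediate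
19 | (2E,4S,5Z,8R)-8-acetoxy-4-(tert-butyldimethylsilyloxy)-6-iodo-2-methoxyhenicosa-2,5-dienal | CCCCCCCCCCCCC[C@H](C/C(I)=C/[C@@H](O[Si](C)(C)C(C)(C)C)/C=C(OC)\C=O)OC(C)=O | intermediate
20 | alkenylchromium chloride from 19, chromium in place of iodine and carrying the sulfonamidate–oxazoline ligand (trivalent chromium) | CCCCCCCCCCCCC[C@H](C/C(=C/[C@@H](O[Si](C)(C)C(C)(C)C)/C=C(OC)\C=O)[Cr](Cl)N(c1c(C)cccc1C1=N[C@@H](C(C)C)CO1)S(C)(=O)=O)OC(C)=O | intermediate (not isolated)
21 | (2R)-1-[(3R,6S)-3-(tert-butyldimethylsilyloxy)-6-hydroxy-5-methoxycyclohexa-1,4-dien-1-yl]pentadecan-2-yl acetate | CCCCCCCCCCCCC[C@H](CC1=C[C@@H](O[Si](C)(C)C(C)(C)C)C=C(OC)[C@H]1O)OC(C)=O | intermediate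
22 | (2R)-1-[(3R,6S)-6-acetoxy-3-(tert-butyldimethylsilyloxy)-5-methoxycyclohexa-1,4-dien-1-yl]pentadecan-2-yl acetate | CCCCCCCCCCCCC[C@H](CC1=C[C@@H](O[Si](C)(C)C(C)(C)C)C=C(OC)[C@H]1OC(C)=O)OC(C)=O | intermediate
23 | (2R)-1-[(3R,6S)-6-acetoxy-3-hydroxy-5-methoxycyclohexa-1,4-dien-1-yl]pentadecan-2-yl acetate (CNP0123936.1) | CCCCCCCCCCCCC[C@H](CC1=C[C@@H](O)C=C(OC)[C@H]1OC(C)=O)OC(C)=O | target

Total step count: 15. Longest linear sequence: 13 steps (steps 1–3 and 6–15).

Steps most likely to fail

Step 13. The ring closure may show poor facial selectivity at C6, or the ligand-bearing chromium reagent may add so slowly that reductive dimerisation of the enal and loss of iodine compete. The fallback sets out from 19 and no longer controls C6 in the ring closure but corrects it afterwards. Compound 19 is cyclised without the chiral ligand (CrCl2, catalytic NiCl2, DMSO, high dilution), where the small ligand-free chromium species reacts fastest. The cis alcohol 21 goes on through step 14. The trans alcohol (2R)-1-[(3R,6R)-3-(tert-butyldimethylsilyloxy)-6-hydroxy-5-methoxycyclohexa-1,4-dien-1-yl]pentadecan-2-yl acetate F1 is separated and treated with AcOH, PPh3 and diisopropyl azodicarboxylate in toluene at 0 °C. This Mitsunobu reaction should give the C6 acetate with inversion, which is 22, where the route is rejoined.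

Step 4. The aluminium amide may attack C4 of the tetronate with loss of methoxide instead of the carbonyl carbon, or 9 may re-close to the lactone before it is silylated. The fallback sets out from 8 and opens the ring by reduction. Treatment with iBu2AlH (CH2Cl2, −78 °C) gives the lactol 4-methoxy-2,5-dihydrofuran-2-ol F2, which is not stored because it dehydrates easily to a furan. It is added cold to an excess of lithium acetylide 11, which should add to the open hydroxy enal form and give the diol (2E,4RS,8R)-2-methoxy-8-(triethylsilyloxy)henicos-2-en-5-yne-1,4-diol F3. Selective silylation of the primary hydroxyl (Et3SiCl, imidazole, CH2Cl2, −40 °C) gives (2E,4RS,8R)-2-methoxy-1,8-bis(triethylsilyloxy)henicos-2-en-5-yn-4-ol F4. Oxidation of its secondary alcohol with MnO2 gives ynone 12, where the route is rejoined.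

Step 7. Discrimination between the two faces of the ketone may be poor because both flanking groups are unsaturated, and the electron-rich product may be re-oxidised by acetone with erosion of selectivity. The fallback sets out from 10 and creates the carbinol centre in the C–C bond formation instead of in a reduction. Reduction of the Weinreb amide with iBu2AlH (THF, −78 °C) gives the aldehyde (E)-3-methoxy-4-(triethylsilyloxy)but-2-enal F5. Alkyne 7 is then added as its zinc alkynylide (Me2Zn, bis(diarylprolinol)phenol ligand, toluene, 0 °C), with the ligand antipode that delivers the alkynyl group to the Re face of the aldehyde. This should give 13 directly, where the route is rejoined.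

Further compounds
F1 | step 13 | (2R)-1-[(3R,6R)-3-(tert-butyldimethylsilyloxy)-6-hydroxy-5-methoxycyclohexa-1,4-dien-1-yl]pentadecan-2-yl acetate | CCCCCCCCCCCCC[C@H](CC1=C[C@@H](O[Si](C)(C)C(C)(C)C)C=C(OC)[C@@H]1O)OC(C)=O
F2 | step 4 | 4-methoxy-2,5-dihydrofuran-2-ol (racemic lactol) | COC1=CC(O)OC1
F3 | step 4 | (2E,4RS,8R)-2-methoxy-8-(triethylsilyloxy)henicos-2-en-5-yne-1,4-diol | CCCCCCCCCCCCC[C@H](CC#CC(O)/C=C(OC)\CO)O[Si](CC)(CC)CC
F4 | step 4 | (2E,4RS,8R)-2-methoxy-1,8-bis(triethylsilyloxy)henicos-2-en-5-yn-4-ol | CCCCCCCCCCCCC[C@H](CC#CC(O)/C=C(OC)\CO[Si](CC)(CC)CC)O[Si](CC)(CC)CC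
F5 | step 7 | (E)-3-methoxy-4-(triethylsilyloxy)but-2-enal | O=C/C=C(OC)\CO[Si](CC)(CC)CC
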